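**Retrosynthetic overview**
1. Target 14 is a (2R)-2-hydroxy-4-methyl-1-benzofuran-3(2H)-one with an oxidised farnesyl chain (C1′–C12′) on C2. The benzene ring is bought (12); the furanone ring (O1–C2–C3–C3a–C7a) is the only ring made and is closed last.
2. Enabling feature: C2 carries ring O1, an OH and the C3 acyl carbon, so it is a carboxyl-level carbon. O1–C2(OH)–C3(=O) is therefore the arrested tetrahedral intermediate of an acyl transfer from an aryl ester to an aroyl anion. Disconnecting C2–C3 gives the achiral 2-formyl-3-methylphenyl ester 13, closed by a chiral carbene catalyst that also sets C2.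
3. 13 ⇒ phenol 12 + acid 11 (esterification); the C1′–C2 bond of 11 ⇒ CO + allylic carbonate 9 (palladium-catalysed carbonylation).
4. The dienone of 9 ⇒ enal 4 + C4 alkyne 5 (alkenylzinc addition forming C8′–C9′, then oxidation); 4 ⇒ geraniol 1 (carbonate formation, E-selective allylic oxidation).
5. Ring order: benzene ring (purchased) → furanone ring (step 9).

Key step: step 9

Assumption: the C2 hemiketal can open to the 1,2-diketone; it is taken to hold its configuration under neutral, aprotic, cold handling, so C2 is set in the last step and the target is not exposed to base, acid or protic nucleophiles afterwards.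

**Route**

Step 1
Reactants: 1 geraniol
Product: 2 (2E)-3,7-dimethylocta-2,6-dien-1-yl methyl carbonate (geranyl methyl carbonate)
Conditions: ClCO2Me, pyridine, CH2Cl2, 0 °C
Reagents that add atoms: methyl chloroformate, COC(=O)Cl
Why: O-acylation of the primary allylic alcohol by a chloroformate (carbonate formation) with pyridine as HCl scavenger leaves both olefins untouched and installs the group that later deactivates the 2,3-olefin and serves as the leaving group for carbonylation.

Step 2
Reactants: 2 geranyl methyl carbonate
Product: 3 (2E,6E)-8-hydroxy-3,7-dimethylocta-2,6-dien-1-yl methyl carbonate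
Conditions: SeO2 (0.3 equiv), t-BuOOH (3 equiv), salicylic acid (0.1 equiv), CH2Cl2, rt
Reagents that add atoms: tert-butyl hydroperoxide, CC(C)(C)OO
Why: Catalytic SeO2/t-BuOOH allylic oxidation (ene reaction, then [2,3]-sigmatropic shift) should attack the electron-rich terminal isopropylidene unit at its E-methyl group, the 2,3-olefin being deactivated by the allylic carbonate, which fixes the 6E geometry of the new allylic alcohol.

Step 3
Reactants: 3 (2E,6E)-8-hydroxy carbonate
Product: 4 (2E,6E)-3,7-dimethyl-8-oxoocta-2,6-dien-1-yl methyl carbonate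
Conditions: MnO2 (excess), CH2Cl2, rt
Reagents that add atoms: none
Why: MnO2 oxidation of a primary allylic alcohol should stop at the enal under neutral conditions without E/Z isomerisation and without touching the carbonate.

Step 4
Reactants: 4 (2E,6E)-8-oxo carbonate; 5 trimethyl[(2-methylbut-3-yn-2-yl)oxy]silane
Product: 8 racemic (2E,6E,9E)-8-hydroxy-3,7,11-trimethyl-11-[(trimethylsilyl)oxy]dodeca-2,6,9-trien-1-yl methyl carbonate, via alkenylzirconocene chloride 6 (not isolated), via alkenylmethylzinc 7 (not isolated)
Conditions: 5, Cp2Zr(H)Cl, CH2Cl2, rt; Me2Zn, toluene, −65 °C; then 4, 0 °C; aq NH4Cl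
Reagents that add atoms: none
Why: Syn hydrozirconation of the terminal alkyne places zirconium on the terminal carbon and so sets the 9E alkene, and zirconium-to-zinc transmetalation gives an alkenylzinc that should add 1,2 to the enal without attacking the carbonate (Wipf alkenylation), the new carbinol centre being racemic and removed in step 5.

Step 5
Reactants: 8 racemic bis-allylic alcohol
Product: 9 (2E,6E,9E)-3,7,11-trimethyl-8-oxo-11-[(trimethylsilyl)oxy]dodeca-2,6,9-trien-1-yl methyl carbonate
Conditions: MnO2 (excess), CH2Cl2, rt
Reagents that add atoms: none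
Why: MnO2 oxidation of the doubly allylic secondary alcohol should give the cross-conjugated dienone under neutral conditions that keep the tertiary TMS ether, the carbonate and all three E olefins.

Step 6
Reactants: 9 dienone carbonate
Product: 10 methyl (3E,7E,10E)-4,8,12-trimethyl-9-oxo-12-[(trimethylsilyl)oxy]trideca-3,7,10-trienoate
Conditions: Pd(OAc)2 (5 mol %), PPh3 (10 mol %), CO (20 atm), THF, 50 °C
Reagents that add atoms: carbon monoxide, [C-]#[O+]
Why: Tsuji decarboxylative carbonylation, in which zerovalent palladium ionises the allylic carbonate, CO inserts at the less hindered terminus of the π-allyl complex and the methoxide released with CO2 captures the acyl palladium, should give the linear β,γ-unsaturated ester with the E geometry retained.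

Step 7
Reactants: 10 methyl ester
Product: 11 (3E,7E,10E)-12-hydroxy-4,8,12-trimethyl-9-oxotrideca-3,7,10-trienoic acid
Conditions: LiOH·H2O, THF/MeOH/H2O (3:1:1), 0 °C; then 1 M HCl to pH 4, 0 °C
Reagents that add atoms: lithium hydroxide, [Li+].[OH-]
Why: Saponification of the unhindered methyl ester, with the tertiary TMS ether cleaved by the same hydroxide/methanol medium, should be faster at 0 °C than conjugate addition to the hindered dienone or migration of the β,γ double bond.

Step 8
Reactants: 11 acid; 12 2-hydroxy-6-methylbenzaldehyde
Product: 13 2-formyl-3-methylphenyl (3E,7E,10E)-12-hydroxy-4,8,12-trimethyl-9-oxotrideca-3,7,10-trienoate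
Conditions: N,N'-diisopropylcarbodiimide, DMAP (5 mol %), CH2Cl2, 0 °C
Reagents that add atoms: none
Why: Steglich esterification (carbodiimide activation with catalytic DMAP) should acylate the phenol in preference to the hindered tertiary alcohol, and the low temperature and small amount of DMAP should avoid enolisation of the β,γ-unsaturated acyl group.

Step 9
Reactants: 13 2-formyl-3-methylphenyl ester
Product: 14 (2R)-2-hydroxy-2-[(2E,6E,9E)-11-hydroxy-3,7,11-trimethyl-8-oxododeca-2,6,9-trien-1-yl]-4-methyl-1-benzofuran-3(2H)-one
Conditions: cis-2-(pentafluorophenyl)-5a,10b-dihydro-4H,6H-indeno[2,1-b][1,2,4]triazolo[4,3-d][1,4]oxazin-2-ium tetrafluoroborate (10 mol %, of the handedness that delivers the 2R configuration), i-Pr2NEt (8 mol %), 4 Å MS, toluene (0.02 M), 0 °C to rt, Ar; filtration through pH 7 buffered silica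
Reagents that add atoms: none
Why: Proposed new method: the triazolylidene adds to the formyl group of 13 and proton transfer gives the Breslow intermediate, whose nucleophilic carbon (future C3) attacks the neighbouring aryl ester carbonyl (future C2) to form the C2–C3 bond, after which the C2 alkoxide takes the proton of the C3 carbinol and the carbene leaves from C3, giving the C3 ketone and keeping C2 as the hemiketal; the closest known reaction type is the catalytic asymmetric intramolecular crossed benzoin reaction of aryl aldehydes with tethered ketones, here with an aryl ester as acceptor. The furanone ring (O1, C2, C3, C3a, C7a) closes in the 5-exo-trig mode. The C2 stereocentre is created in the C–C bond formation under catalyst control, the aminoindanol backbone shielding one face of the Breslow intermediate; the enantiomer of the salt that gives the R product is chosen by a test run. The step needs chemoselectivity for acyl-anion addition over enolisation of the β,γ-unsaturated aryl ester (aldol condensation onto the formyl group, double-bond migration) and over Stetter addition to the dienone; the acidic N-C6F5 azolium (which needs only a substoichiometric hindered amine), the proximity of formyl and ester groups, high dilution and the hindered β-carbons of the dienone should secure this. It also needs the product to keep its configuration, which the absence of free base and the shielding of the C3 ketone by the C4 methyl group and the quaternary C2 (slow carbene re-addition) should secure.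

**Compound list**
1 | geraniol, (2E)-3,7-dimethylocta-2,6-dien-1-ol | OC/C=C(\C)CCC=C(C)C | starting material
2 | (2E)-3,7-dimethylocta-2,6-dien-1-yl methyl carbonate | COC(=O)OC/C=C(\C)CCC=C(C)C | intermediate
3 | (2E,6E)-8-hydroxy-3,7-dimethylocta-2,6-dien-1-yl methyl carbonate | COC(=O)OC/C=C(\C)CC/C=C(\C)CO | intermediate
4 | (2E,6E)-3,7-dimethyl-8-oxoocta-2,6-dien-1-yl methyl carbonate | COC(=O)OC/C=C(\C)CC/C=C(\C)C=O | intermediate
5 | trimethyl[(2-methylbut-3-yn-2-yl)oxy]silane | C#CC(C)(C)O[Si](C)(C)C | starting material
6 | chlorobis(cyclopentadienyl)[(1E)-3-methyl-3-[(trimethylsilyl)oxy]but-1-en-1-yl]zirconium (not isolated) | C[Si](C)(C)OC(C)(C)/C=C/[Zr](Cl)(C1C=CC=C1)C1C=CC=C1 | intermediate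
7 | methyl[(1E)-3-methyl-3-[(trimethylsilyl)oxy]but-1-en-1-yl]zinc (not isolated) | C[Zn]/C=C/C(C)(C)O[Si](C)(C)C | intermediate
8 | racemic (2E,6E,9E)-8-hydroxy-3,7,11-trimethyl-11-[(trimethylsilyl)oxy]dodeca-2,6,9-trien-1-yl methyl carbonate | COC(=O)OC/C=C(\C)CC/C=C(\C)C(O)/C=C/C(C)(C)O[Si](C)(C)C | intermediate
9 | (2E,6E,9E)-3,7,11-trimethyl-8-oxo-11-[(trimethylsilyl)oxy]dodeca-2,6,9-trien-1-yl methyl carbonate | COC(=O)OC/C=C(\C)CC/C=C(\C)C(=O)/C=C/C(C)(C)O[Si](C)(C)C | intermediate
10 | methyl (3E,7E,10E)-4,8,12-trimethyl-9-oxo-12-[(trimethylsilyl)oxy]trideca-3,7,10-trienoate | COC(=O)C/C=C(\C)CC/C=C(\C)C(=O)/C=C/C(C)(C)O[Si](C)(C)C | intermediate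
11 | (3E,7E,10E)-12-hydroxy-4,8,12-trimethyl-9-oxotrideca-3,7,10-trienoic acid | OC(=O)C/C=C(\C)CC/C=C(\C)C(=O)/C=C/C(C)(C)O | intermediate
12 | 2-hydroxy-6-methylbenzaldehyde | Cc1cccc(O)c1C=O | starting material
13 | 2-formyl-3-methylphenyl (3E,7E,10E)-12-hydroxy-4,8,12-trimethyl-9-oxotrideca-3,7,10-trienoate | Cc1cccc(OC(=O)C/C=C(\C)CC/C=C(\C)C(=O)/C=C/C(C)(C)O)c1C=O | intermediate
14 | (2R)-2-hydroxy-2-[(2E,6E,9E)-11-hydroxy-3,7,11-trimethyl-8-oxododeca-2,6,9-trien-1-yl]-4-methyl-1-benzofuran-3(2H)-one | C/C(=C\C[C@@]1(O)Oc2cccc(C)c2C1=O)CC/C=C(\C)C(=O)/C=C/C(C)(C)O | target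

**Summary**
Total step count: 9. Longest linear sequence: 9 steps (1 to 14).

**Steps most likely to fail**

Step 9 (proposed new method). The ring closure may lose to enolisation of the activated β,γ-unsaturated aryl ester followed by intramolecular aldol condensation onto the formyl group, or to acyl transfer from the aryl ester to the carbene. The acyl-anion addition is estimated to be near thermoneutral, so conversion may stall. Enantiomeric purity may erode through reversible carbene addition or ring–chain tautomerism of the hemiketal. The fallback uses known chemistry, sets out from 9 and comes back at 14. Carbonate 9 is used in a zerovalent-palladium-catalysed allylic alkylation (Pd(PPh3)4, THF, rt) of commercial 4-methyl-1-benzofuran-3(2H)-one F1, taken in excess to hold back double allylation; this should give racemic 4-methyl-2-[(2E,6E,9E)-3,7,11-trimethyl-8-oxo-11-[(trimethylsilyl)oxy]dodeca-2,6,9-trien-1-yl]-1-benzofuran-3(2H)-one F2 by attack at the less hindered allyl terminus. The TMS ether is removed with AcOH/THF/H2O at rt to give racemic 2-[(2E,6E,9E)-11-hydroxy-3,7,11-trimethyl-8-oxododeca-2,6,9-trien-1-yl]-4-methyl-1-benzofuran-3(2H)-one F3. The acidic C2–H of F3 is then removed with NaN(SiMe3)2 (1.05 equiv, THF, −78 °C) and the enolate is hydroxylated under reagent control with (1S)-(+)-(10-camphorsulfonyl)oxaziridine (Davis asymmetric enolate hydroxylation; the antipode is taken if a test run shows the other sense), with an AcOH quench at −78 °C, to give 14. In this variant the furanone ring is purchased and C2 is set in the last operation.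

Step 6. The released methoxide may add to the dienone before CO insertion, the hindered π-allyl palladium complex may undergo β-hydride elimination to a triene, and syn–anti isomerisation of the π-allyl complex may erode the 2E geometry. The fallback moves the homologation to the start, where the substrate is a plain allylic carbonate; it sets out from 2 and comes back at 10. Carbonate 2 is carbonylated under the same Tsuji conditions to methyl (3E)-4,8-dimethylnona-3,7-dienoate F4, from which any Z isomer can be removed on AgNO3-impregnated silica. SeO2/t-BuOOH oxidation gives methyl (3E,7E)-9-hydroxy-4,8-dimethylnona-3,7-dienoate F5, and MnO2 gives methyl (3E,7E)-4,8-dimethyl-9-oxonona-3,7-dienoate F6. The alkenylzinc 7, made from 5 via 6 as in step 4, is added to give racemic methyl (3E,7E,10E)-9-hydroxy-4,8,12-trimethyl-12-[(trimethylsilyl)oxy]trideca-3,7,10-trienoate F7, and MnO2 oxidation gives 10.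

Step 8. During carboxyl activation the β,γ double bond may migrate into conjugation, and once the formyl-bearing aryl ester is formed, amine-promoted intramolecular aldol condensation may convert it into a coumarin. The fallback masks the aldehyde during acylation; it sets out from 11 and 12 and comes back at 13. Phenol 12 is converted with ethane-1,2-diol (cat. TsOH, toluene, Dean–Stark) into 2-(1,3-dioxolan-2-yl)-3-methylphenol F8. F8 is acylated with 11 (N,N'-diisopropylcarbodiimide, cat. DMAP, CH2Cl2, 0 °C) to give 2-(1,3-dioxolan-2-yl)-3-methylphenyl (3E,7E,10E)-12-hydroxy-4,8,12-trimethyl-9-oxotrideca-3,7,10-trienoate F9, which has no formyl group to condense with. PPTS in wet acetone then releases the aldehyde to give 13.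

Further compounds
F1 | step 9 | 4-methyl-1-benzofuran-3(2H)-one | Cc1cccc2OCC(=O)c12
F2 | step 9 | racemic 4-methyl-2-[(2E,6E,9E)-3,7,11-trimethyl-8-oxo-11-[(trimethylsilyl)oxy]dodeca-2,6,9-trien-1-yl]-1-benzofuran-3(2H)-one | C/C(=C\CC1Oc2cccc(C)c2C1=O)CC/C=C(\C)C(=O)/C=C/C(C)(C)O[Si](C)(C)C
F3 | step 9 | racemic 2-[(2E,6E,9E)-11-hydroxy-3,7,11-trimethyl-8-oxododeca-2,6,9-trien-1-yl]-4-methyl-1-benzofuran-3(2H)-one | C/C(=C\CC1Oc2cccc(C)c2C1=O)CC/C=C(\C)C(=O)/C=C/C(C)(C)O
F4 | step 6 | methyl (3E)-4,8-dimethylnona-3,7-dienoate | COC(=O)C/C=C(\C)CCC=C(C)C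
F5 | step 6 | methyl (3E,7E)-9-hydroxy-4,8-dimethylnona-3,7-dienoate | COC(=O)C/C=C(\C)CC/C=C(\C)CO
F6 | step 6 | methyl (3E,7E)-4,8-dimethyl-9-oxonona-3,7-dienoate | COC(=O)C/C=C(\C)CC/C=C(\C)C=O
F7 | step 6 | racemic methyl (3E,7E,10E)-9-hydroxy-4,8,12-trimethyl-12-[(trimethylsilyl)oxy]trideca-3,7,10-trienoate | COC(=O)C/C=C(\C)CC/C=C(\C)C(O)/C=C/C(C)(C)O[Si](C)(C)C
F8 | step 8 | 2-(1,3-dioxolan-2-yl)-3-methylphenol | Cc1cccc(O)c1C1OCCO1
F9 | step 8 | 2-(1,3-dioxolan-2-yl)-3-methylphenyl (3E,7E,10E)-12-hydroxy-4,8,12-trimethyl-9-oxotrideca-3,7,10-trienoate | Cc1cccc(OC(=O)C/C=C(\C)CC/C=C(\C)C(=O)/C=C/C(C)(C)O)c1C1OCCO1
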